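The first half-life of the starting material by self-condensation alone, at full charge, is 19.2 s, which is shorter than the 80 s feed.

    starting material ⇌ intermediate + leaving ligand, settled at all times (K1 = 1.8 × 10⁻⁵ M, ΔH1 = 26.0 kJ mol⁻¹)
    coupling partner + intermediate → target (k2 = 39 L mol⁻¹ s⁻¹, Ea2 = 53.0 kJ mol⁻¹)
    2 starting material → self-condensation product (k3 = 13 L mol⁻¹ s⁻¹, Ea3 = 37.0 kJ mol⁻¹)
    (constants at 25 °C)

| setting | Thursday's | Friday's | Sunday's | Monday's |
|---|---|---|---|---|
| starting material | 2.0 mM (fed, over 80 s) | 2.0 mM | 2.0 mM | 2.0 mM (in portions, 5, over 80 s) |
| coupling partner | 2.40 mM | 2.40 mM (fed, over 80 s) | 2.40 mM (fed, over 80 s) | 2.40 mM |
| temperature | 25 °C |  | 25 °C | 25 °C |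
| time | 1.5 min | 1.5 min | 1.5 min | 1.5 min |
| remark | all else is in the flask from the start; the feed brings no volume worth counting | the addition at 5 °C, then warmed to 25 °C; the feed brings no volume worth counting | all else is in the flask from the start; the feed brings no volume worth counting | first portion at the start, last at 80 s |

- percent here means starting material units held: one self-condensation product counts as two
- for a step with 2 of a species take k times the square, and two of it per event
- constants are those at 25 °C; use the activation energies and enthalpies for any other temperature

* the flask that comes out highest in amount of self-condensation product, in percent of the starting material charged; "all alike" if 1.5 percentage points covers them all (Thursday's / Friday's / Sunday's / Monday's / all alike)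
* amount of self-condensation product at the end, in percent of the starting material charged, Thursday's
* amount of self-condensation product at the end, in percent of the starting material charged, Friday's
* amount of self-condensation product at the end, in percent of the starting material charged, Sunday's
* amount of self-condensation product at the end, in percent of the starting material charged, Monday's

The starting material is the limiting reagent, at 2.0 mM against 2.40 mM of coupling partner, so I write its balance:

charge = c(starting material) + c(intermediate) + c(target) + 2 c(self-condensation product)

Each intermediate frees one leaving ligand, and the intermediate stays at balance:

c(leaving ligand) = c(intermediate) + c(target)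

c(intermediate) = K c(starting material) / c(leaving ligand)

Dividing the self-condensation loss by the coupling loss gives a selectivity factor S, the units lost to self-condensation for each unit of target:

S = c(starting material) c(leaving ligand) / (g c(coupling partner))

Here g is the split constant, the coupling constant times the balance constant over 2 times the self-condensation constant, 0.0270 mM at 25 °C.

I reckon Sunday's, which starts with its whole charge of starting material and no coupling partner. Self-condensation alone leaves this fraction of the starting material at the end:

17.6%

For 19.2 s in Sunday's, I take the starting material as 1.00 mM and the coupling partner fed as 0.577 mM. I take the leaving ligand as about equal to the intermediate, 0.134 mM. So: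

S = 8.61

self-condensation product = 73.8%

The weak link is one S for the whole run. Target adds leaving ligand, and the feed adds coupling partner. So I let S hold up to 45.0 s, when I take the starting material as 29.9% and the target as 7.29%. From these values:

c(target) = 0.146 mM

c(intermediate) = 0.0540 mM

S = 3.28

self-condensation product = 72.2%

I commit to 72.2% for Sunday's and name it highest. Thursday's and Monday's bring their starting material in over the feed time, and Friday's starts cold, though I reckon no figure for these three.

The forecast names Sunday's, with 45% for Thursday's, 61% for Friday's, 74% for Sunday's against my 72.2%, and 46% for Monday's, holding that “feeding it in (Thursday's, Monday's) keeps its concentration low”.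

The simulation gives Sunday's as highest: 46.4% for Thursday's, 60.2% for Friday's, 73.3% for Sunday's and 42.8% for Monday's.

In Sunday's at 0.750 min, the standing amounts give S = 2.83, against my 3.28. At that moment self-condensation takes more starting material than coupling, and Sunday's ends at 73.3% self-condensation product with 10.9% target. At the end of Monday's, S = 5.30. The same flask as Monday's with 8.0 mM of starting material stands higher at its end, at S = 18.6, with 73.0% self-condensation product and 6.85% target.

The rate constants come from no measurement; the flask was simulated.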